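- In a one-step world, starting material + partner → double product, early double product at fixed starting material grows in proportion to partner, an apparent reaction order of 1, and it rises or holds to the last moment, so its highest point stands at the end.

| setting | south-west | north-west | flask |
|---|---|---|---|
| starting material | 0.020 M | 0.020 M | 0.020 M |
| partner | 0.030 M | 0.015 M | 0.0300 M |
| remark | the very flask that is asked about, followed so far | run made earlier |  |
| time |  |  | 2.5 d |

| run | time / h | double product / % |
|---|---|---|
| south-west | 2.00 | 4.8 |
| south-west | 4.00 | 7.6 |
| south-west | 8.00 | 7.9 |
| south-west | 20.0 | 9.7 |
| north-west | 2.00 | 1.7 |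
| north-west | 5.00 | 2.8 |
| north-west | 10.0 | 3.5 |
| north-west | 25.0 | 3.3 |

(scatter of a reading: 1 percentage point)

1. time up to 2.5 d at which double product stands highest
2. the amount of double product, in percent of the starting material charged, at that time

- Define n as the logarithm of the ratio of highest double-product readings, south-west over north-west, divided by the logarithm of their partner ratio: n = 1.47.
- Turn the question round: for order 1 held out to these readings, south-west's 9.7% would have to read 7.00%, a gap of 2.7 percentage points against a scatter of 1 point per reading, so the one-step world is disfavoured, not excluded.
- My own reckoning: the asked flask has south-west's charge, so I expect a height near the reading of 9.7% and, with n larger than 1, I guess at a peak inside the window; the rise of 1.8 points between the last two south-west readings stands against a scatter of 1 point per reading.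
- The forecast differs on time: 2.5 d and 9.2%, with “There is no clear sign of decay”.
- The asked flask peaks at 0.359 d with 9.58%, then falls to 5.38% at 2.50 d.

    starting material + partner → single product (k = 0.00240 M⁻¹ s⁻¹)
    double product ⇌ isomer of the product (K = 5.40, k = 5.00 × 10⁻⁵ s⁻¹)
    2 starting material → self-condensation product (k = 5.30 × 10⁻⁶ M⁻¹ s⁻¹)
    partner + double product → triple product (k = 0.00260 M⁻¹ s⁻¹)
    partner + single product → double product (k = 0.00150 M⁻¹ s⁻¹)

- Carry n to the neighbouring flask with 0.018 M of partner: scaling the asked flask's 9.58% by the partner ratio raised to n gives 4.52%, and that neighbour reaches 5.10%, more than the scaling gave. At 2.50 d that neighbour holds 2.68% double product, with 34% of its starting material and 0.070% of its partner left.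

Readings and results were computed for substances that don't exist.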